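All constants are assumed; the result is computed.

3 questions stand on two flasks.

- part of the substrate that has reacted at the end, dusk
- part of the substrate that has reacted at the end, midnight
- what raising the equivalents of scavenger from its lowest to its highest value here does to the part of the substrate that has reacted (changes below 5 percentage points count as none) (it rises / it falls / no change)

- dusk: substrate 0.10 M; partner 0.800 equiv; scavenger 0.500 equiv (fed, over 5.0 s); time 3.0 min
- midnight: substrate 0.10 M; partner 0.800 equiv; scavenger 0.750 equiv (fed, over 5.0 s); time 3.0 min

    scavenger + released group → scavenged by-product (k1 = 67 M⁻¹ s⁻¹)
    partner + released group ⇌ idle adduct, settled at all times (K2 = 7.1 M⁻¹)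
    partner + target → over-reaction product (k3 = 0.78 M⁻¹ s⁻¹)
    substrate + partner ⇌ target + released group (K4 = 0.10, k4 = 9.2 M⁻¹ s⁻¹)

- released group is meant together with its idle adduct
- run time (dusk): 3.0 min

**Two amounts.** In dusk and midnight, substrate stays converted when its released group reaches scavenger, and each such move costs one partner. Target spends partner as well, through over-reaction. In dusk the forward half-life of substrate, 0.94 s with the other concentrations as charged and the way back not counted, is short against 3.0 min. So this reckoning treats the end as a matter of two amounts: the scavenger charge, and what the partner charge can pay for.

**Partner price.** Released group either meets scavenger, at 67 M⁻¹ s⁻¹, or returns with target, at 92.0 M⁻¹ s⁻¹, a larger constant than capture. This reckoning takes substrate, target and scavenger as about equal mid-run. One lasting move then needs 2.37 forward moves, and target takes 0.0848 partner per forward move. That gives the partner price, the partner spent per substrate converted for good: 1.20.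

**The crossing.** The partner charge pays for 0.666 of scavenger. Dusk lies below that crossing, so this reckoning makes scavenger the limiting reagent and expects 0.500 equiv of substrate to react. Midnight lies above it, so the reckoning makes partner the limit, at 0.666 of substrate.

**The forecast.** It gives 50.5% (48% to 54%) for dusk and 74% (70% to 76%) for midnight, and says it rises, “with a few percent of it diverted into over-reaction”. For midnight it differs from the reckoning here.

**The result.** Dusk reaches 50.2% and midnight 65.4%: it rises, by 15 percentage points, and the difference in scavenger charge is the main reason for that rise. Left ten times as long, dusk stands at 50.0% and midnight at 65.4%.

**Midnight's price.** Midnight ends with partner at 0%, scavenger at 12.9% of its charge and over-reaction product at 14.6%, which reads as a price of 1.22 against the reckoned 1.20. The return of target and released group is part of that price: with it struck out, midnight reaches 74.9% instead of 65.4%.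

**Second flask.** The neighbour of dusk with 0.480 equiv of partner can pay, at the same price, for 0.400, below its scavenger charge. Computed, 42.9% reacts, with partner at 0% and scavenger at 14%.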